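**Retrosynthetic overview** (labdane numbering C1–C20 throughout)
- Feature the strategy rests on: C4 of ring A carries two identical CH2OH arms (C18, C19) and is bonded to the ring-fusion carbon C5. C4 is therefore read as a reduced malonate carbon, and C4–C5 as a former alkylidene malonate C4=C5.
- Disconnections: C12–C13 by B-alkyl Suzuki coupling; C5–C10 and C3–C4 together by a type 1 intramolecular Diels–Alder reaction of C4=C5 with the diene C10(C20)=C1–C2=C3; C4=C5 by Knoevenagel condensation; C8–C9 by enantioselective Ireland–Claisen rearrangement of a trienyl ester.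
- Ring order: the chain stays acyclic through step 13, and rings A and B close together in step 14. The bought butenolide ring is attached in step 17, and the leftover C1=C2 alkene (no stereocentre there) is hydrogenated in step 18.

Key step: step 14

Assumption: the (S,S)-diazaborolidine is written as the controller that leads to (8S,9R). The sense of induction must be checked on acid 15, and the equally accessible (R,R)-controller is used if it proves opposite.

Step 1
Reactants: 1 (E)-3-methylpent-2-en-4-yn-1-ol
Product: 2 (E)-3-methylpent-2-en-4-ynal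
Conditions: MnO2 (activated), CH2Cl2, rt
Reagents that add atoms: none
Why: Allylic alcohol oxidation on MnO2 touches only the activated carbinol, spares the terminal alkyne and keeps the E geometry of the future C10=C1 bond.

Step 2
Reactants: 2 (E)-3-methylpent-2-en-4-ynal
Product: 3 (3E)-4-methylhexa-1,3-dien-5-yne
Conditions: MePPh3Br, n-BuLi, Et2O, 0 °C; then 2, −78 → 0 °C; pentane/silica filtration, kept as a concentrated solution (volatile)
Reagents that add atoms: methyltriphenylphosphonium bromide, C[P+](c1ccccc1)(c1ccccc1)c1ccccc1.[Br-]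
Why: Wittig methylenation adds C3, since the non-stabilised ylide attacks the aldehyde much faster than it could deprotonate the alkyne and the existing alkene is not involved.

Step 3
Reactants: 3 (3E)-4-methylhexa-1,3-dien-5-yne
Product: 5 (4E)-4-methylhepta-4,6-dien-2-yn-1-ol, via lithium acetylide 4 (not isolated)
Conditions: n-BuLi, THF, −78 °C; (CH2O)n, −78 °C → rt; H2O
Reagents that add atoms: paraformaldehyde (reacts as formaldehyde), C=O
Why: Deprotonation of the terminal alkyne and 1,2-addition of the alkynyllithium to formaldehyde installs C12 as a propargylic carbinol.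

Step 4
Reactants: 5 (4E)-4-methylhepta-4,6-dien-2-yn-1-ol
Product: 7 (2E,4E)-4-methylhepta-2,4,6-trien-1-ol, via cyclic alkenylaluminate 6 (not isolated)
Conditions: NaAlH2(OCH2CH2OMe)2, THF, 0 °C → rt; H2O, 0 °C
Reagents that add atoms: none
Why: Hydroxyl-directed trans-hydroalumination of a propargylic alcohol puts hydride on C11 and holds aluminium on C9 in a five-membered ring, so protonolysis with retention should give only the E C11=C9 alkene while the diene is untouched.

Step 5
Reactants: 8 δ-valerolactone
Product: 9 sodium 5-hydroxypentanoate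
Conditions: NaOH (1.0 equiv), H2O/MeOH, rt → 50 °C; evaporated to dryness
Reagents that add atoms: sodium hydroxide, [Na+].[OH-]
Why: Saponification opens the lactone, and isolation as the dry carboxylate salt prevents relactonisation.

Step 6
Reactants: 9 sodium 5-hydroxypentanoate
Product: 10 tert-butyldimethylsilyl 5-(tert-butyldimethylsilyloxy)pentanoate
Conditions: TBSCl (2.3 equiv), imidazole, DMF, rt
Reagents that add atoms: tert-butyldimethylsilyl chloride, CC(C)(C)[Si](C)(C)Cl
Why: Standard silylation caps both the primary hydroxyl and the carboxylate, which makes the material organic-soluble and easy to purify.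

Step 7
Reactants: 10 tert-butyldimethylsilyl 5-(tert-butyldimethylsilyloxy)pentanoate
Product: 11 5-(tert-butyldimethylsilyloxy)pentanoic acid
Conditions: K2CO3, MeOH/THF/H2O, rt; then 1 M HCl to pH 4, 0 °C
Reagents that add atoms: none
Why: A silyl ester is far more labile to mild basic solvolysis than a primary TBS ether, so only the ester Si–O bond is cleaved.

Step 8
Reactants: 7 (2E,4E)-4-methylhepta-2,4,6-trien-1-ol; 11 5-(tert-butyldimethylsilyloxy)pentanoic acid
Product: 12 (2E,4E)-4-methylhepta-2,4,6-trien-1-yl 5-(tert-butyldimethylsilyloxy)pentanoate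
Conditions: DCC, DMAP (cat.), CH2Cl2, 0 °C → rt
Reagents that add atoms: none
Why: Steglich esterification joins the two fragments under near-neutral conditions that spare the ionisable trienyl alcohol and the silyl ether.

Step 9
Reactants: 12 (2E,4E)-4-methylhepta-2,4,6-trien-1-yl 5-(tert-butyldimethylsilyloxy)pentanoate
Product: 15 (2S,3R,4E)-2-[3-(tert-butyldimethylsilyloxy)propyl]-3-ethenyl-4-methylhepta-4,6-dienoic acid, via boron ketene acetal 13 (not isolated), via boryl carboxylate 14 (not isolated)
Conditions: (S,S)-ArSO2NHCH(Ph)CH(Ph)NHSO2Ar [Ar = 3,5-(CF3)2C6H3], BBr3, CH2Cl2, rt, then vacuum; 12, iPr2NEt, CH2Cl2, −78 °C, then −20 °C, several days; aqueous work-up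
Reagents that add atoms: none
Why: Enantioselective Ireland–Claisen rearrangement of a chiral boron ketene acetal, in which iPr2NEt in CH2Cl2 gives the enolate with the C7 chain cis to O–B, this geometry and the E allyl alkene pass through a chair to the syn C8/C9 relation, and the C2-symmetric diazaborolidine shields one of the two mirror-image chairs so that (8S,9R) should prevail.

Step 10
Reactants: 15 (2S,3R,4E)-2-[3-(tert-butyldimethylsilyloxy)propyl]-3-ethenyl-4-methylhepta-4,6-dienoic acid
Product: 16 methyl (2S,3R,4E)-2-[3-(tert-butyldimethylsilyloxy)propyl]-3-ethenyl-4-methylhepta-4,6-dienoate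
Conditions: MeI, K2CO3, DMF, 0 °C → rt
Reagents that add atoms: iodomethane, CI
Why: O-alkylation of the carboxylate uses a base far too weak to remove the C8 or C9 hydrogen, so both stereocentres are kept.

Step 11
Reactants: 16 methyl (2S,3R,4E)-2-[3-(tert-butyldimethylsilyloxy)propyl]-3-ethenyl-4-methylhepta-4,6-dienoate
Product: 17 methyl (2S,3R,4E)-3-ethenyl-2-(3-hydroxypropyl)-4-methylhepta-4,6-dienoate
Conditions: camphorsulfonic acid (10 mol %), MeOH, 0 °C; Et3N quench before concentration; used at once
Reagents that add atoms: none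
Why: Acid-catalysed methanolysis of the primary silyl ether is fast at 0 °C, methanol as solvent holds the hydroxy ester/δ-lactone equilibrium on the open side, and neutralising the acid before evaporation freezes that state.

Step 12
Reactants: 17 methyl (2S,3R,4E)-3-ethenyl-2-(3-hydroxypropyl)-4-methylhepta-4,6-dienoate
Product: 18 methyl (2S,3R,4E)-3-ethenyl-4-methyl-2-(3-oxopropyl)hepta-4,6-dienoate
Conditions: DMP [1,1,1-triacetoxy-1,1-dihydro-1,2-benziodoxol-3(1H)-one], CH2Cl2, 0 °C → rt
Reagents that add atoms: none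
Why: The periodinane oxidation takes the C5 alcohol to the aldehyde quickly and without strong acid or base, so it outruns lactonisation and leaves alkenes and stereocentres alone.

Step 13
Reactants: 18 methyl (2S,3R,4E)-3-ethenyl-4-methyl-2-(3-oxopropyl)hepta-4,6-dienoate; 19 dimethyl malonate
Product: 20 trimethyl (5S,6R,7E)-6-ethenyl-7-methyldeca-1,7,9-triene-1,1,5-tricarboxylate
Conditions: piperidine (10 mol %), AcOH (10 mol %), 4 Å MS, CH2Cl2, rt; short silica filtration
Reagents that add atoms: none
Why: Knoevenagel condensation under piperidinium acetate catalysis turns an enolisable aliphatic aldehyde and one equivalent of malonate into the isolable alkylidene malonate, and the sieves remove water so that bis-addition is limited.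

Step 14
Reactants: 20 trimethyl (5S,6R,7E)-6-ethenyl-7-methyldeca-1,7,9-triene-1,1,5-tricarboxylate
Product: 21 trimethyl (4aS,5R,6S,8aS)-5-ethenyl-4a-methyl-1,2,4a,5,6,7,8,8a-octahydronaphthalene-1,1,6-tricarboxylate (labdane numbering 5S,8S,9R,10S; trans ring fusion; C1=C2 alkene)
Conditions: toluene (ca. 5 mM), BHT (10 mol %), 110 °C, Ar
Reagents that add atoms: none
Why: This is a concerted, asynchronous, normal-demand [4+2] cycloaddition of the type 1 intramolecular Diels–Alder class (1,7,9-decatrienes with a terminally activated dienophile, here an alkylidene 1,3-dicarbonyl acceptor): the geminal esters lower the LUMO of C4=C5 so that C5–C10 bonding leads and C3–C4 bonding follows, well below the temperature at which the inside C20 methyl could give up a hydrogen in a 1,5-shift. Ring A closes as the boat-like six-centre cycloaddition ring (C10, C1, C2, C3, C4, C5), and ring B closes in the fused mode through the four-atom tether C6–C9, which folds as a chair. C10 is set by the choice of diene face: with the C8 ester and the C9 vinyl group equatorial on the chair tether, H9 nearly eclipses C10=C1 (least A(1,3) strain) and the vinyl group points away from the dienophile, whereas the opposite face would force both groups axial. C5 is set relative to C10 by the E geometry of C10=C1 and the exo placement of C6: the ester trans to C6 can stay coplanar with the alkene and takes the endo position, while the ester cis to C6 is twisted out of plane and stays exo together with the tether, which places H5 anti to C20 (trans fusion). C4 bears two equal esters, so no endo/exo isomers arise there, and an ene pathway is closed because bonding at C10 would require transfer of a vinylic hydrogen. The step therefore needs trans over cis fusion and one diene face, and the (8S,9R) pair and the geminal diester of the substrate secure both.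

Step 15
Reactants: 21 trimethyl (4aS,5R,6S,8aS)-5-ethenyl-4a-methyl-1,2,4a,5,6,7,8,8a-octahydronaphthalene-1,1,6-tricarboxylate
Product: 22 (5S,8S,9R,10S)-13,14,15,16-tetranorlabda-1,11-diene-17,18,19-triol
Conditions: LiAlH4, THF, 0 °C → rt; H2O, aq. NaOH
Reagents that add atoms: none
Why: Hydride reduction converts all three esters into primary alcohols in one operation, removes the only epimerisable position (C8) and leaves the two unactivated alkenes alone.

Step 16
Reactants: 22 (5S,8S,9R,10S)-13,14,15,16-tetranorlabda-1,11-diene-17,18,19-triol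
Product: 23 (5S,8S,9R,10S)-17,18,19-tris(tert-butyldimethylsilyloxy)-13,14,15,16-tetranorlabda-1,11-diene
Conditions: TBSOTf (3.5 equiv), 2,6-lutidine, CH2Cl2, 0 °C → rt
Reagents that add atoms: tert-butyldimethylsilyl trifluoromethanesulfonate, CC(C)(C)[Si](C)(C)OS(=O)(=O)C(F)(F)F
Why: The silyl triflate is reactive enough to cap the neopentyl C18 and C19 hydroxyls as well as C17, which removes all O–H bonds before the borane chemistry.

Step 17
Reactants: 23 (5S,8S,9R,10S)-17,18,19-tris(tert-butyldimethylsilyloxy)-13,14,15,16-tetranorlabda-1,11-diene; 24 3-bromofuran-2(5H)-one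
Product: 26 (5S,8S,9R,10S)-17,18,19-tris(tert-butyldimethylsilyloxy)labda-1,13-dien-16,15-olide, via B-alkyl-9-BBN adduct 25 (not isolated)
Conditions: 9-BBN, THF, rt → 40 °C; then 24, PdCl2(dppf) (10 mol %), AsPh3, Cs2CO3, DMF/THF/H2O, rt → 40 °C
Reagents that add atoms: none
Why: 9-BBN adds anti-Markovnikov to the monosubstituted C11=C12 alkene far faster than to the neopentyl, disubstituted ring alkene C1=C2, and the resulting primary alkylborane undergoes B-alkyl Suzuki–Miyaura coupling after zerovalent palladium inserts into the activated α-bromo enoate C–Br bond, forming C12–C13.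

Step 18
Reactants: 26 (5S,8S,9R,10S)-17,18,19-tris(tert-butyldimethylsilyloxy)labda-1,13-dien-16,15-olide
Product: 27 (5S,8S,9R,10S)-17,18,19-tris(tert-butyldimethylsilyloxy)labd-13-en-16,15-olide
Conditions: H2 (1 atm), RhCl(PPh3)3 (15 mol %), benzene/EtOH 1:1, rt
Reagents that add atoms: none
Why: Homogeneous hydrogenation with RhCl(PPh3)3 discriminates by substitution, so the cis-disubstituted C1=C2 alkene should bind on the face opposite C20 and be reduced, while the trisubstituted, conjugated C13=C14 alkene of the butenolide is left and no stereocentre is formed.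

Step 19
Reactants: 27 (5S,8S,9R,10S)-17,18,19-tris(tert-butyldimethylsilyloxy)labd-13-en-16,15-olide
Product: 28 3-{2-[(1R,2S,4aS,8aS)-2,5,5-tris(hydroxymethyl)-8a-methyldecahydronaphthalen-1-yl]ethyl}furan-2(5H)-one (CNP0271381.1)
Conditions: HF·pyridine, THF/pyridine, 0 °C → rt
Reagents that add atoms: none
Why: Buffered acidic fluoride removes all three primary silyl ethers and avoids the basic conditions that could open or isomerise the butenolide.

**Compound list**
1 | (E)-3-methylpent-2-en-4-yn-1-ol | C#C/C(C)=C/CO | starting material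
2 | (E)-3-methylpent-2-en-4-ynal | C#C/C(C)=C/C=O | intermediate
3 | (3E)-4-methylhexa-1,3-dien-5-yne | C#C/C(C)=C/C=C | intermediate
4 | lithium acetylide of 3 | [Li]C#C/C(C)=C/C=C | intermediate
5 | (4E)-4-methylhepta-4,6-dien-2-yn-1-ol | OCC#C/C(C)=C/C=C | intermediate
6 | sodium cyclic alkenylaluminate (five-membered O–Al–C9 ring) | [Na+].COCCO[Al-]1(OCCOC)OCC=C1/C(C)=C/C=C | intermediate
7 | (2E,4E)-4-methylhepta-2,4,6-trien-1-ol | OC/C=C/C(C)=C/C=C | intermediate
8 | δ-valerolactone | O=C1CCCCO1 | starting material
9 | sodium 5-hydroxypentanoate | [Na+].[O-]C(=O)CCCCO | intermediate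
10 | tert-butyldimethylsilyl 5-(tert-butyldimethylsilyloxy)pentanoate | CC(C)(C)[Si](C)(C)OCCCCC(=O)O[Si](C)(C)C(C)(C)C | intermediate
11 | 5-(tert-butyldimethylsilyloxy)pentanoic acid | O=C(O)CCCCO[Si](C)(C)C(C)(C)C | intermediate
12 | (2E,4E)-4-methylhepta-2,4,6-trien-1-yl 5-(tert-butyldimethylsilyloxy)pentanoate | C=C/C=C(C)/C=C/COC(=O)CCCCO[Si](C)(C)C(C)(C)C | intermediate
13 | boron ketene acetal of 12, (4S,5S)-diazaborolidin-2-yl, C7 chain cis to O–B | CC(C)(C)[Si](C)(C)OCCC/C=C(\OB1N(S(=O)(=O)c2cc(C(F)(F)F)cc(C(F)(F)F)c2)[C@@H](c2ccccc2)[C@H](c2ccccc2)N1S(=O)(=O)c1cc(C(F)(F)F)cc(C(F)(F)F)c1)OC/C=C/C(C)=C/C=C | intermediate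
14 | boryl carboxylate of acid 15 | O=C(OB1N(S(=O)(=O)c2cc(C(F)(F)F)cc(C(F)(F)F)c2)[C@@H](c2ccccc2)[C@H](c2ccccc2)N1S(=O)(=O)c1cc(C(F)(F)F)cc(C(F)(F)F)c1)[C@@H](CCCO[Si](C)(C)C(C)(C)C)[C@@H](C=C)/C(C)=C/C=C | intermediate
15 | (2S,3R,4E)-2-[3-(tert-butyldimethylsilyloxy)propyl]-3-ethenyl-4-methylhepta-4,6-dienoic acid | OC(=O)[C@@H](CCCO[Si](C)(C)C(C)(C)C)[C@@H](C=C)/C(C)=C/C=C | intermediate
16 | methyl (2S,3R,4E)-2-[3-(tert-butyldimethylsilyloxy)propyl]-3-ethenyl-4-methylhepta-4,6-dienoate | COC(=O)[C@@H](CCCO[Si](C)(C)C(C)(C)C)[C@@H](C=C)/C(C)=C/C=C | intermediate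
17 | methyl (2S,3R,4E)-3-ethenyl-2-(3-hydroxypropyl)-4-methylhepta-4,6-dienoate | COC(=O)[C@@H](CCCO)[C@@H](C=C)/C(C)=C/C=C | intermediate
18 | methyl (2S,3R,4E)-3-ethenyl-4-methyl-2-(3-oxopropyl)hepta-4,6-dienoate | COC(=O)[C@@H](CCC=O)[C@@H](C=C)/C(C)=C/C=C | intermediate
19 | dimethyl malonate | COC(=O)CC(=O)OC | starting material
20 | trimethyl (5S,6R,7E)-6-ethenyl-7-methyldeca-1,7,9-triene-1,1,5-tricarboxylate | COC(=O)[C@@H](CCC=C(C(=O)OC)C(=O)OC)[C@@H](C=C)/C(C)=C/C=C | intermediate
21 | trimethyl (4aS,5R,6S,8aS)-5-ethenyl-4a-methyl-1,2,4a,5,6,7,8,8a-octahydronaphthalene-1,1,6-tricarboxylate | C[C@@]12C=CCC(C(=O)OC)(C(=O)OC)[C@H]1CC[C@H](C(=O)OC)[C@H]2C=C | intermediate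
22 | (5S,8S,9R,10S)-13,14,15,16-tetranorlabda-1,11-diene-17,18,19-triol | C[C@@]12C=CCC(CO)(CO)[C@H]1CC[C@H](CO)[C@H]2C=C | intermediate
23 | (5S,8S,9R,10S)-17,18,19-tris(tert-butyldimethylsilyloxy)-13,14,15,16-tetranorlabda-1,11-diene | C[C@@]12C=CCC(CO[Si](C)(C)C(C)(C)C)(CO[Si](C)(C)C(C)(C)C)[C@H]1CC[C@H](CO[Si](C)(C)C(C)(C)C)[C@H]2C=C | intermediate
24 | 3-bromofuran-2(5H)-one | O=C1OCC=C1Br | starting material
25 | B-(C12-alkyl)-9-borabicyclo[3.3.1]nonane from 23 | C[C@@]12C=CCC(CO[Si](C)(C)C(C)(C)C)(CO[Si](C)(C)C(C)(C)C)[C@H]1CC[C@H](CO[Si](C)(C)C(C)(C)C)[C@H]2CCB1C2CCCC1CCC2 | intermediate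
26 | (5S,8S,9R,10S)-17,18,19-tris(tert-butyldimethylsilyloxy)labda-1,13-dien-16,15-olide | C[C@@]12C=CCC(CO[Si](C)(C)C(C)(C)C)(CO[Si](C)(C)C(C)(C)C)[C@H]1CC[C@H](CO[Si](C)(C)C(C)(C)C)[C@H]2CCC1=CCOC1=O | intermediate
27 | (5S,8S,9R,10S)-17,18,19-tris(tert-butyldimethylsilyloxy)labd-13-en-16,15-olide | C[C@@]12CCCC(CO[Si](C)(C)C(C)(C)C)(CO[Si](C)(C)C(C)(C)C)[C@H]1CC[C@H](CO[Si](C)(C)C(C)(C)C)[C@H]2CCC1=CCOC1=O | intermediate
28 | 3-{2-[(1R,2S,4aS,8aS)-2,5,5-tris(hydroxymethyl)-8a-methyldecahydronaphthalen-1-yl]ethyl}furan-2(5H)-one | C[C@@]12CCCC(CO)(CO)[C@H]1CC[C@H](CO)[C@H]2CCC1=CCOC1=O | target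

**Total step count:** 19. **Longest linear sequence:** 16 steps (1 → 28 through steps 1–4 and 8–19).

**Steps most likely to fail**

1. **Step 14.** The s-cis diene must tuck the C20 methyl inside, and C5 must bond to the fully substituted terminus C10 against the natural polarity of the diene.
   - What may go wrong: the cycloaddition may be slow enough for diene polymerisation or double-bond migration to compete, and the preference for trans over cis fusion may erode.
   - Fallback: it sets out from aldehyde 18 and comes back at triol 22. The open-chain malonate is replaced by the cyclic, far more electrophilic 2,2-dimethyl-1,3-dioxane-4,6-dione (Meldrum's acid). Condensation with 18 (piperidinium acetate cat., CH2Cl2, rt) would give the alkylidene Meldrum's acid F1. Its locked coplanar dicarbonyl should let the same C5–C10/C3–C4 closure run as a domino Knoevenagel–cycloaddition at or slightly above room temperature, giving the spiro-fused octalin F2. LiAlH4 in THF then reduces the dioxanedione and the C17 ester together to 22.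

2. **Step 9.**
   - What may go wrong: the Lewis acidic bromoborane may ionise the trienyl ester, enolisation may give a mixture of enolate geometries, the rearrangement at −20 °C may be very slow, and facial discrimination may be incomplete.
   - Fallback: it sets out from ester 12 and comes back at acid 15. Reagent control is given up for a racemic Ireland–Claisen rearrangement followed by classical resolution. LiN(iPr)2 in THF/DMPU at −78 °C and then Me3SiCl gives the silyl ketene acetal F3 (C7 chain cis to OSi). On warming it rearranges through the same chair to the racemic syn trimethylsilyl ester F4, and mild aqueous hydrolysis gives the racemic syn acid F5. Fractional crystallisation with 1-phenylethylamine (whichever enantiomer gives the less soluble salt of the wanted acid) gives the ammonium salt F6. Dilute HCl frees 15 from that salt.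

3. **Step 17.**
   - What may go wrong: the base needed for transmetalation may deprotonate or hydrolyse the bromobutenolide faster than coupling occurs, and β-hydride elimination or protodeboronation of the alkyl partner may take over.
   - Fallback: it sets out from 23 (through borane 25) and comes back at 26. The C12–C13 bond is made by enolate alkylation instead of cross-coupling. Oxidation of 25 with NaOH/H2O2 gives the primary alcohol F7, and I2, PPh3 and imidazole convert it into the iodide F8. 3-(Phenylsulfanyl)oxolan-2-one F9 (from α-bromo-γ-butyrolactone, PhSH, Et3N) is deprotonated with LiN(iPr)2 in THF/DMPU and alkylated with F8 to the sulfide lactone F10 (C13 epimers, of no consequence). One equivalent of mCPBA at −78 → 0 °C gives the sulfoxide F11, because sulfur is oxidised far faster than the hindered C1=C2 alkene. Heating in toluene over CaCO3 brings about syn elimination toward C14 and gives 26.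

**Further compounds**
F1 | step 14 | methyl (2S,3R,4E)-2-[3-(2,2-dimethyl-4,6-dioxo-1,3-dioxan-5-ylidene)propyl]-3-ethenyl-4-methylhepta-4,6-dienoate | COC(=O)[C@@H](CCC=C1C(=O)OC(C)(C)OC1=O)[C@@H](C=C)/C(C)=C/C=C
F2 | step 14 | spiro[1,3-dioxane-4,6-dione-5,C4] trans-octalin C17 methyl ester (5S,8S,9R,10S) | C[C@@]12C=CCC3(C(=O)OC(C)(C)OC3=O)[C@H]1CC[C@H](C(=O)OC)[C@H]2C=C
F3 | step 9 | trimethylsilyl ketene acetal of 12, C7 chain cis to OSi | CC(C)(C)[Si](C)(C)OCCC/C=C(\O[Si](C)(C)C)OC/C=C/C(C)=C/C=C
F4 | step 9 | racemic syn trimethylsilyl ester | C[Si](C)(C)OC(=O)[C@@H](CCCO[Si](C)(C)C(C)(C)C)[C@@H](C=C)/C(C)=C/C=C.C[Si](C)(C)OC(=O)[C@H](CCCO[Si](C)(C)C(C)(C)C)[C@H](C=C)/C(C)=C/C=C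
F5 | step 9 | racemic syn acid | OC(=O)[C@@H](CCCO[Si](C)(C)C(C)(C)C)[C@@H](C=C)/C(C)=C/C=C.OC(=O)[C@H](CCCO[Si](C)(C)C(C)(C)C)[C@H](C=C)/C(C)=C/C=C
F6 | step 9 | 1-phenylethylammonium salt of the (2S,3R)-acid (hand of the amine not drawn) | [O-]C(=O)[C@@H](CCCO[Si](C)(C)C(C)(C)C)[C@@H](C=C)/C(C)=C/C=C.CC([NH3+])c1ccccc1
F7 | step 17 | (5S,8S,9R,10S)-17,18,19-tris(tert-butyldimethylsilyloxy)-13,14,15,16-tetranorlabd-1-en-12-ol | C[C@@]12C=CCC(CO[Si](C)(C)C(C)(C)C)(CO[Si](C)(C)C(C)(C)C)[C@H]1CC[C@H](CO[Si](C)(C)C(C)(C)C)[C@H]2CCO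
F8 | step 17 | corresponding C12 iodide | C[C@@]12C=CCC(CO[Si](C)(C)C(C)(C)C)(CO[Si](C)(C)C(C)(C)C)[C@H]1CC[C@H](CO[Si](C)(C)C(C)(C)C)[C@H]2CCI
F9 | step 17 | 3-(phenylsulfanyl)oxolan-2-one | O=C1OCCC1Sc1ccccc1
F10 | step 17 | C13 phenylsulfanyl lactone (C13 epimers) | C[C@@]12C=CCC(CO[Si](C)(C)C(C)(C)C)(CO[Si](C)(C)C(C)(C)C)[C@H]1CC[C@H](CO[Si](C)(C)C(C)(C)C)[C@H]2CCC1(Sc2ccccc2)CCOC1=O
F11 | step 17 | C13 phenylsulfinyl lactone (isomers at C13 and S) | C[C@@]12C=CCC(CO[Si](C)(C)C(C)(C)C)(CO[Si](C)(C)C(C)(C)C)[C@H]1CC[C@H](CO[Si](C)(C)C(C)(C)C)[C@H]2CCC1(S(=O)c2ccccc2)CCOC1=O
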